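## Structural features

The target is an acylated cyclohexane: the quinic acid ring (C1–C6, carboxyl carbon C7) with no further ring apart from the two aryl groups of its acyl residues. C1 is quaternary and carries a tertiary hydroxyl and the free carboxyl, C2 and C6 are methylenes, and C3, C4 and C5 are three contiguous oxygen-bearing stereocentres. O3 carries an (E)-caffeoyl (3,4-dihydroxycinnamoyl) ester and O4 an (E)-p-coumaroyl (4-hydroxycinnamoyl) ester, while O5 and O1 are free. O3 and O4 are cis to each other and to O1, whereas O5 is trans to O4 and cis to the carboxyl, which is the configuration of (−)-quinic acid. Two different esters on neighbouring cis oxygens beside a free hydroxyl invite acyl migration under base, the catechol is easily oxidised, and the conjugated alkenes exclude hydrogenolysis or hydride chemistry once the esters are in place. The real difficulty is twofold: building the tetra-oxygenated ring with four stereocentres, and telling four hydroxyls apart so that two different acyl groups reach O3 and O4 specifically. The key step exploits the C3–C4 cis-diol, flanked by the oxygenated C5 on one side and the C2 methylene on the other: C3 and C4 can both be aldehyde carbons of an open chain C3–C2–C1–C6–C5–C4, and their reductive union closes the ring. The cis relation of C7 and O5 is used afterwards to tie them as a γ-lactone, which masks O5 and turns O3 equatorial and O4 axial.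

## Logic of the disconnections

29 ⇒ 28. No carbon–carbon bond is cut: three aryl O–H bonds become O–acetyl bonds and C7 is joined to O5 as a γ-lactone. The lactone hides the acid and O5 in one stroke and the acetates silence the phenols, so the precursor is neutral and has one free (tertiary) hydroxyl. The demand is that the last step cleaves one lactone and three aryl acetates but neither alkyl cinnamate, and lets no acyl group move to O5; this points to acid, not base.

28 ⇒ 24 + 26 (through 27). The O4–acyl bond is cut. O4 is axial in the lactone and the least reactive secondary position, so it is acylated last, when it is the only secondary hydroxyl left. The gain is that the p-coumaroyl unit becomes a one-step derivative of 25. The forward step must acylate a hindered hydroxyl and spare the tertiary O1.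

24 ⇒ 20 + 22 (through 23). The O3–acyl bond is cut. In 20 the bicyclic frame gives three hydroxyls of graded reactivity (O3 equatorial, O4 axial, O1 tertiary), so the problem of four similar hydroxyls shrinks to a kinetic choice. The forward step must stop at mono-acylation of O3.

22 ⇒ 21 and 26 ⇒ 25. Only O–acetyl bonds are cut; both acids become commercial hydroxycinnamic acids. The forward steps are plain acetylations.

20 ⇒ 18 (through 19). The lactone bond C7–O5 is cut; O1 and C7 are tied to one acetal carbon and O5 is silylated. In 18 the only free groups are the two hydroxyls made in the ring closure, and one acid treatment unmasks everything and lactonises. This set is preferred to an ether on the tertiary O1, an alkyl ester and a benzyl ether on O5 for three reasons: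
- that set needs etherification of a hindered tertiary α-hydroxy ester;
- it exposes a C5 alkoxide to a C1 ester during basic alkylation, which invites γ-lactonisation;
- it costs separate hydrogenolysis and lactonisation steps after the ring closure.

The acetal is present from the first step onwards. The demand is that acetal and silyl ether survive ozone and SmI2.

18 ⇒ 16 (through 17). The C3–C4 bond is cut and the ring opens to a 1,6-dialdehyde. A vicinal cis-diol is the retron of a reductive carbonyl coupling, and the oxygenated C5 next to C4 supplies the stereochemical lever. One ring, one C–C bond and two stereocentres vanish, leaving C1 and C5 on an open chain. The forward step must be intramolecular, cis-selective, anti to O5, and must leave the acetal carbonyl alone.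

16 ⇒ 14 (through 15). The two C=O bonds become C=C bonds: C3 is the inner carbon of an allyl group and C4 the inner carbon of a 2-methylprop-1-enyl group. Enolisable, epimerisable aldehydes are thus carried as alkenes and released together. The demand is one ozonolysis with no other ozone-sensitive group, and immediate use of the product.

14 ⇒ 13 ⇒ 11 (through 12). The O5–Si bond and then the C5–H bond are removed, so C5 becomes a ketone between an alkenyl group and the C6 methylene. Catalyst-controlled enone reduction is the most dependable way to set an isolated carbinol 1,3 to a quaternary centre. A trisubstituted alkenyl group is chosen over a vinyl group because it is better distinguished from the methylene side and gives a stable enone. The reductant must not hydroborate the allyl group, and O5 must be capped before it can attack the ring carbonyl.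

11 ⇒ 8 + 9, and 8 ⇒ 6 (through 10 and 7). The C4–C5 acyl–alkenyl bond and the amide C–N bond are cut, which traces the side chain to the free carboxyl arm of 6. The Grignard reagent must choose the amide over the ring carbonyl.

6 ⇒ 3 + 4 (through 5). The C1–C2 bond is cut. A quaternary carbinol next to a carboxyl is the retron for alkylating the enolate of an α-hydroxy acid, and the acetal centre stores the chirality while C1 is trigonal. The electrophile must enter anti to the tert-butyl group, which means net retention at C1.

3 ⇒ 1 + 2. The two acetal C–O bonds are cut. 1 supplies C1, C6, C7, the future C5 carbon and the C1 configuration; 2 is the auxiliary. The acetalisation must favour the five-membered ring and the cis isomer.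

## Other disconnections considered

Alternative 1: The cut is the C1–O1 bond. The ring is bought complete as (−)-shikimic acid A1, which already holds C3, C4 and C5 correctly.
- Forward key step: A1 would be turned (ester, 3,4-acetonide, 5-silyl ether, ester reduction) into the C7 allylic alcohol A2. A Sharpless asymmetric epoxidation in the L-(+)-tartrate series would then place oxygen on C1=C2 to give the oxirane A3. Hydride opening at C2, re-oxidation of C7 and acid would lead to 20.
- In its favour: the ring and three stereocentres come from the pool, only C1 is made, the substrate is a primary allylic alcohol (the ideal class for this reaction), and no C–C bond is formed.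
- Against it here: the oxygen must arrive on the face syn to the C3 acetonide oxygen, so the catalyst has to overrule the substrate. C7 is reduced and oxidised again. Oxidation beside a tertiary hydroxyl risks glycol cleavage. The acetonide and silyl groups of A3 protect exactly the oxygens that must be acylated, so they must be dismantled to reach 20. A1 also costs more than 19.
- Comparison: on structure the alternative is the better (one new stereocentre against three). On mechanism it is at least the equal (concerted, catalyst-controlled oxygen transfer against substrate-controlled ketyl coupling). On step economy the two are about equal up to 20. The chosen plan has the merit of creating the carbocycle itself.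

Alternative 2: The cuts are C5–C6 and C1–C2, two aldol bonds, leading to phosphoenolpyruvate A4 and D-erythrose 4-phosphate A5.
- Forward key step: in one pot a DAHP synthase would join A4 and A5 to the open-chain heptulosonate A6, and a dehydroquinate synthase would cyclise it to 3-dehydroquinic acid A7. Reduction of the C3 ketone (a quinate dehydrogenase, or a hydride) would give 19 and then 20.
- In its favour: two C–C bonds, the ring and C1 arise in water without protecting groups, C4 and C5 come from A5, and stereocontrol is absolute. On step economy and on stereocontrol it is the better of the two plans.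
- Against it here: A5 is costly and unstable and is normally generated in situ. Two enzymes must be produced, and the cyclase needs NAD+ and a divalent metal ion. The very polar A7 must be isolated from dilute aqueous solution. A chemical C3 reduction could give both epimers.
- Comparison: the alternative copies biosynthesis up to a commodity and leaves the real difficulty, the regioselective double acylation, unchanged; on that point the plans are equal. For a synthesis laboratory the chosen plan is more practical.

Alternative 3: The cuts are C2–C3 and C1–C6, a [4+2] disconnection to buta-1,3-diene A8 and 2-(benzoyloxy)acrolein A9.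
- Forward key step: a chiral acid catalyst would give the Diels–Alder adduct A10 with C1 set. Oxidation of the aldehyde, halolactonisation onto the alkene and elimination would give the bicyclic alkene A11. Dihydroxylation anti to the lactone bridge and debenzoylation would give 20.
- In its favour: the materials are cheap and achiral, one catalytic step sets C1, and a rigid lactone relays it to C5 and then to C3 and C4 by very predictable reactions. The count to 20 is lower than in the chosen plan, which makes it the better on step economy. O1 can also stay benzoylated during the acylations, a real advantage.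
- Against it here: A8 is a gas and the least reactive diene. The whole absolute configuration rests on one enantioselective event with an unsubstituted diene, with crystallisation as the only means of upgrading. A9 must be prepared. A late benzoate would have to be removed beside two cinnamates.
- Comparison: the chosen plan is the better on security of C1, which comes enantiopure from 1. It is the equal in that both plans reach 20.

Key step: step 8

Remark (assumption on the chemistry): the locants C1–C7 and O1–O5 are those of the quinic acid core of 29 and are kept for all intermediates, open-chain ones included. 9 is taken to be bought as its THF solution, and 23 and 27 are used crude after removal of volatiles.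

Step 1
Reactants: 1 (S)-malic acid; 2 pivalaldehyde
Product: 3 2-[(2S,4S)-2-tert-butyl-5-oxo-1,3-dioxolan-4-yl]acetic acid
Conditions: p-TsOH·H2O (cat.), H2SO4 (cat.), pentane, reflux, Dean–Stark; recrystallisation
Reagents that add atoms: none
Why: Acid-catalysed acetalisation of the α-hydroxy acid gives the five-membered dioxolanone and leaves the β-carboxyl free, which tells the two acid groups apart. The acetal carbon equilibrates, and the more stable cis isomer (tert-butyl and CH2CO2H on one face) should be obtained pure by crystallisation.

Step 2
Reactants: 3 2-[(2S,4S)-2-tert-butyl-5-oxo-1,3-dioxolan-4-yl]acetic acid; 4 allyl bromide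
Product: 6 2-[(2S,4S)-2-tert-butyl-5-oxo-4-(prop-2-en-1-yl)-1,3-dioxolan-4-yl]acetic acid, via dilithium enolate 5 (not isolated)
Conditions: LiN(SiMe3)2 (2.2 equiv), THF, −78 °C; then 4, −78 → −20 °C; cold 1 M HCl
Reagents that add atoms: none
Why: Alkylation of a chiral dioxolanone enolate (self-regeneration of stereocentres): one equivalent of base makes the carboxylate, the second the ring enolate, and the acetal centre keeps the stereochemical information while C1 is trigonal. Allyl bromide should approach anti to the tert-butyl group, so allyl takes the place of the former hydrogen and C1 forms with net retention, as the target requires.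

Step 3
Reactants: 6 2-[(2S,4S)-2-tert-butyl-5-oxo-4-(prop-2-en-1-yl)-1,3-dioxolan-4-yl]acetic acid
Product: 8 2-[(2S,4S)-2-tert-butyl-5-oxo-4-(prop-2-en-1-yl)-1,3-dioxolan-4-yl]-N-methoxy-N-methylacetamide, via acyl imidazolide 7 (not isolated)
Conditions: CDI, CH2Cl2, 0 °C → rt; then MeNHOMe·HCl, rt
Reagents that add atoms: N,O-dimethylhydroxylamine hydrochloride, CNOC.Cl
Why: Standard amide formation through an acyl imidazolide. The near-neutral conditions leave the nucleophile-sensitive dioxolanone alone and no stereocentre is involved.

Step 4
Reactants: 8 2-[(2S,4S)-2-tert-butyl-5-oxo-4-(prop-2-en-1-yl)-1,3-dioxolan-4-yl]-N-methoxy-N-methylacetamide; 9 (2-methylprop-1-en-1-yl)magnesium bromide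
Product: 11 (2S,5S)-2-tert-butyl-5-(4-methyl-2-oxopent-3-en-1-yl)-5-(prop-2-en-1-yl)-1,3-dioxolan-4-one, via magnesium hemiaminal chelate 10 (not isolated)
Conditions: 9 (1.3 equiv), THF, −78 → −20 °C; poured into cold 1 M HCl
Reagents that add atoms: none
Why: Weinreb ketone synthesis: the chelate 10 should not collapse before the acidic quench, so the ketone never meets the Grignard reagent. The amide carbonyl sits on a methylene whereas the ring carbonyl is attached to the fully substituted C1, which should steer the bulky alkenyl nucleophile to the amide. The β,β-dimethyl enone should neither add the liberated amine nor polymerise as a vinyl ketone might.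

Step 5
Reactants: 11 (2S,5S)-2-tert-butyl-5-(4-methyl-2-oxopent-3-en-1-yl)-5-(prop-2-en-1-yl)-1,3-dioxolan-4-one
Product: 13 (2S,5S)-2-tert-butyl-5-[(2R)-2-hydroxy-4-methylpent-3-en-1-yl]-5-(prop-2-en-1-yl)-1,3-dioxolan-4-one, via catecholborate ester 12 (not isolated)
Conditions: (S)-2-methyl-CBS-oxazaborolidine (0.2 equiv), catecholborane (1.8 equiv), toluene, −78 °C; MeOH, pH 7 buffer
Reagents that add atoms: none
Why: Corey–Bakshi–Shibata reduction: the alkenyl group acts as the large and the C6 methylene as the small substituent, so the (S)-catalyst should deliver hydride to the face that gives the (R)-carbinol, the C5 configuration of the target. Catecholborane at −78 °C is chosen because it does not hydroborate the allyl group or reduce the dioxolanone, and the neutral work-up gives the new hydroxyl little chance to attack the ring carbonyl.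

Step 6
Reactants: 13 (2S,5S)-2-tert-butyl-5-[(2R)-2-hydroxy-4-methylpent-3-en-1-yl]-5-(prop-2-en-1-yl)-1,3-dioxolan-4-one
Product: 14 (2S,5S)-2-tert-butyl-5-[(2R)-2-(tert-butyldimethylsilyloxy)-4-methylpent-3-en-1-yl]-5-(prop-2-en-1-yl)-1,3-dioxolan-4-one
Conditions: TBSOTf (1.2 equiv), 2,6-lutidine, CH2Cl2, −78 °C
Reagents that add atoms: tert-butyldimethylsilyl trifluoromethanesulfonate, CC(C)(C)[Si](C)(C)OS(=O)(=O)C(F)(F)F
Why: Silylation of a secondary alcohol with a silyl triflate and a hindered pyridine base is fast at −78 °C and forms no alkoxide, so O5 should be capped before it can transacylate the dioxolanone. The silyl ether is inert to ozone and SmI2 and cannot chelate samarium.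

Step 7
Reactants: 14 (2S,5S)-2-tert-butyl-5-[(2R)-2-(tert-butyldimethylsilyloxy)-4-methylpent-3-en-1-yl]-5-(prop-2-en-1-yl)-1,3-dioxolan-4-one
Product: 16 (2R)-2-(tert-butyldimethylsilyloxy)-3-[(2S,4R)-2-tert-butyl-5-oxo-4-(2-oxoethyl)-1,3-dioxolan-4-yl]propanal, via bis-ozonide 15 (not isolated)
Conditions: O3, CH2Cl2, −78 °C (Sudan Red 7B end point); PPh3, −78 °C → rt; rapid silica plug; used at once
Reagents that add atoms: ozone, [O-][O+]=O
Why: Ozonolysis with reductive work-up cleaves both alkenes in one operation, the allyl group to the C3 aldehyde and the 2-methylprop-1-enyl group to the C4 aldehyde. The dye end point limits ozone contact with the acetal C–H bond, and neutral work-up with immediate use should avoid epimerisation at C5 and β-elimination of O1.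

Step 8
Reactants: 16 (2R)-2-(tert-butyldimethylsilyloxy)-3-[(2S,4R)-2-tert-butyl-5-oxo-4-(2-oxoethyl)-1,3-dioxolan-4-yl]propanal
Product: 18 5-O-TBS-quinic acid (S)-pivalaldehyde acetal (spiro 2-tert-butyl-1,3-dioxolan-4-one at C1; 3-OH and 4-OH cis and trans to 5-OTBS), via bis(diiodosamarium) diolate 17 (not isolated)
Conditions: SmI2 (3.0 equiv, 0.1 M in THF), t-BuOH (3 equiv), THF (0.01 M in 16), −78 °C → rt; aq. NaHCO3/KNaC4H4O6
Reagents that add atoms: none
Why: SmI2 (divalent samarium) transfers one electron to an aldehyde to give a samarium-bound ketyl; the oxophilic trivalent samarium also binds the second carbonyl oxygen, the ketyl carbon adds to that carbonyl carbon (or, after a second electron transfer, the two ketyls combine) and C3–C4 forms, a second equivalent of reductant completing the diolate 17, which is protonated on work-up. The closest known reaction type is the SmI2 pinacol cyclisation of sugar-derived 1,6-dialdehydes to cis-cyclohexane-1,2-diols used for cyclitols. The one ring that closes is the cyclohexane, formed in the 6-exo-trig mode (the attacked C=O is exocyclic to the ring being made). C3 is controlled by C4 through the metal: both oxygens are held on one samarium in the cyclic transition state, so the diol should be cis. C4 is controlled by C5: the C4–O(Sm) bond turns away from the C5–O bond of the bulky, non-chelating silyl ether (dipole and steric avoidance), so O4 should end up trans to O5. The step needs three selectivities: aldehyde over the dioxolanone carbonyl, secured because esters and lactones are not reduced by SmI2 in THF at low temperature without strongly donating additives; ring closure over intermolecular coupling or simple reduction, secured by dilution and by the quaternary C1 (gem-disubstituent effect); and cis/anti diastereoselection, secured as described. The α-silyloxy group is a poor leaving group, so the C4 ketyl should not fragment, and the new alkoxides lie on the face opposite C7, so they cannot open the dioxolanone.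

Step 9
Reactants: 18 5-O-TBS-quinic acid (S)-pivalaldehyde acetal
Product: 20 1,5-quinide [(1S,3R,4R,5R)-1,3,4-trihydroxy-6-oxabicyclo[3.2.1]octan-7-one], via quinic acid 19 (not isolated)
Conditions: 2 M aq. HCl/THF (1:1), 50 °C; evaporate; p-TsOH·H2O (cat.), toluene/DMF (4:1), reflux, Dean–Stark
Reagents that add atoms: water, O (its oxygen enters the carboxyl group of 19 and is lost again when 20 forms)
Why: Aqueous acid cleaves the silyl ether and opens the acetal, by hydrolysis or by attack of the freed O5 on the ring carbonyl, and both paths meet at 19 in water. Azeotropic dehydration then closes the γ-lactone between C7 and O5, the only hydroxyl cis to the carboxyl; no stereocentre is touched.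

Step 10
Reactants: 21 caffeic acid
Product: 22 (E)-3-(3,4-diacetoxyphenyl)prop-2-enoic acid
Conditions: Ac2O, pyridine, DMAP (cat.), 0 °C → rt; then H2O; 1 M HCl
Reagents that add atoms: acetic anhydride, CC(=O)OC(C)=O
Why: Acetylation of both phenols; any mixed anhydride at the acid is hydrolysed in the aqueous quench. The acetates suppress catechol oxidation and self-acylation in the coupling.

Step 11
Reactants: 20 1,5-quinide; 22 (E)-3-(3,4-diacetoxyphenyl)prop-2-enoic acid
Product: 24 3-O-[(E)-3,4-diacetoxycinnamoyl]-1,5-quinide, via 3,4-diacetoxycinnamoyl chloride 23 (not isolated)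
Conditions: 22, (COCl)2, DMF (cat.), CH2Cl2, 0 °C → rt, evaporate; then 20, pyridine/CH2Cl2, −20 → 0 °C (1.05 equiv of 23)
Reagents that add atoms: none
Why: Acylation of a polyol with an acid chloride in pyridine: the lactone locks the ring so that O3 is equatorial and unhindered, O4 axial and O1 tertiary, so one equivalent of chloride at low temperature without DMAP should go to O3. The C3 configuration is untouched.

Step 12
Reactants: 25 p-coumaric acid
Product: 26 (E)-3-(4-acetoxyphenyl)prop-2-enoic acid
Conditions: Ac2O, pyridine, DMAP (cat.), 0 °C → rt; then H2O; 1 M HCl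
Reagents that add atoms: acetic anhydride, CC(=O)OC(C)=O
Why: Acetylation of the phenol, as in step 10.

Step 13
Reactants: 24 3-O-[(E)-3,4-diacetoxycinnamoyl]-1,5-quinide; 26 (E)-3-(4-acetoxyphenyl)prop-2-enoic acid
Product: 28 3-O-[(E)-3,4-diacetoxycinnamoyl]-4-O-[(E)-4-acetoxycinnamoyl]-1,5-quinide, via 4-acetoxycinnamoyl chloride 27 (not isolated)
Conditions: 26, (COCl)2, DMF (cat.), CH2Cl2, 0 °C → rt, evaporate; then 24, pyridine, DMAP (0.1 equiv), CH2Cl2, 0 °C → rt (1.3 equiv of 27)
Reagents that add atoms: none
Why: DMAP-catalysed esterification of the one remaining secondary hydroxyl, the axial O4. The tertiary O1 beside the lactone carbonyl is much slower and should stay free with a small excess of chloride. A short reaction at or below room temperature limits O3 to O4 acyl migration.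

Step 14
Reactants: 28 3-O-[(E)-3,4-diacetoxycinnamoyl]-4-O-[(E)-4-acetoxycinnamoyl]-1,5-quinide
Product: 29 3-O-(E)-caffeoyl-4-O-(E)-p-coumaroylquinic acid (CNP0077575.1)
Conditions: 2 M aq. HCl/THF (1:3), rt → 35 °C, argon, dark; reverse-phase chromatography
Reagents that add atoms: water, O
Why: Acid-catalysed hydrolysis: the strained γ-lactone and the three aryl acetates (phenols are good leaving groups) should be cleaved faster than the two alkyl cinnamates, and under acid the vicinal esters should not migrate as they would under base. Opening the lactone frees O5 and the acid; no stereocentre is affected.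

Compound list

1 | (S)-malic acid [(2S)-2-hydroxybutanedioic acid] | O[C@H](C(=O)O)CC(=O)O | starting material
2 | pivalaldehyde (2,2-dimethylpropanal) | CC(C)(C)C=O | starting material
3 | 2-[(2S,4S)-2-tert-butyl-5-oxo-1,3-dioxolan-4-yl]acetic acid (tert-butyl and CH2CO2H cis) | OC(=O)C[C@@H]1O[C@H](C(C)(C)C)OC1=O | intermediate
4 | allyl bromide (3-bromoprop-1-ene) | C=CCBr | starting material
5 | dilithium enolate of 3 (lithium carboxylate and lithium ring enolate; acetal centre S) | [Li]OC(=O)CC1=C(O[Li])O[C@@H](C(C)(C)C)O1 | intermediate (not isolated)
6 | 2-[(2S,4S)-2-tert-butyl-5-oxo-4-(prop-2-en-1-yl)-1,3-dioxolan-4-yl]acetic acid (allyl trans to tert-butyl) | OC(=O)C[C@]1(CC=C)O[C@H](C(C)(C)C)OC1=O | intermediate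
7 | acyl imidazolide of 6 [(2S,5S)-2-tert-butyl-5-[2-(imidazol-1-yl)-2-oxoethyl]-5-(prop-2-en-1-yl)-1,3-dioxolan-4-one] | O=C(C[C@]1(CC=C)O[C@H](C(C)(C)C)OC1=O)n1ccnc1 | intermediate (not isolated)
8 | 2-[(2S,4S)-2-tert-butyl-5-oxo-4-(prop-2-en-1-yl)-1,3-dioxolan-4-yl]-N-methoxy-N-methylacetamide | CON(C)C(=O)C[C@]1(CC=C)O[C@H](C(C)(C)C)OC1=O | intermediate
9 | (2-methylprop-1-en-1-yl)magnesium bromide | CC(C)=C[Mg]Br | starting material
10 | bromomagnesium alkoxide of the N-methoxy-N-methyl hemiaminal from 8 and 9 (tetrahedral adduct; carbinol centre undefined) | CON(C)C(O[Mg]Br)(C=C(C)C)C[C@]1(CC=C)O[C@H](C(C)(C)C)OC1=O | intermediate (not isolated)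
11 | (2S,5S)-2-tert-butyl-5-(4-methyl-2-oxopent-3-en-1-yl)-5-(prop-2-en-1-yl)-1,3-dioxolan-4-one | CC(C)=CC(=O)C[C@]1(CC=C)O[C@H](C(C)(C)C)OC1=O | intermediate
12 | catecholborate ester of 13 (O5 bound to the 1,3,2-benzodioxaborole boron) | CC(C)=C[C@H](OB2Oc3ccccc3O2)C[C@]1(CC=C)O[C@H](C(C)(C)C)OC1=O | intermediate (not isolated)
13 | (2S,5S)-2-tert-butyl-5-[(2R)-2-hydroxy-4-methylpent-3-en-1-yl]-5-(prop-2-en-1-yl)-1,3-dioxolan-4-one | CC(C)=C[C@H](O)C[C@]1(CC=C)O[C@H](C(C)(C)C)OC1=O | intermediate
14 | (2S,5S)-2-tert-butyl-5-[(2R)-2-(tert-butyldimethylsilyloxy)-4-methylpent-3-en-1-yl]-5-(prop-2-en-1-yl)-1,3-dioxolan-4-one | CC(C)=C[C@H](O[Si](C)(C)C(C)(C)C)C[C@]1(CC=C)O[C@H](C(C)(C)C)OC1=O | intermediate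
15 | bis(1,2,4-trioxolane) of 14 (both alkenes as ozonides; ozonide carbons undefined) | CC1(C)OOC(O1)[C@H](O[Si](C)(C)C(C)(C)C)C[C@]2(CC3OCOO3)O[C@H](C(C)(C)C)OC2=O | intermediate (not isolated)
16 | (2R)-2-(tert-butyldimethylsilyloxy)-3-[(2S,4R)-2-tert-butyl-5-oxo-4-(2-oxoethyl)-1,3-dioxolan-4-yl]propanal | O=C[C@H](O[Si](C)(C)C(C)(C)C)C[C@]1(CC=O)O[C@H](C(C)(C)C)OC1=O | intermediate
17 | bis(diiodosamarium) 3,4-diolate of 18 (trivalent samarium) | I[Sm](I)O[C@H]1[C@H](O[Si](C)(C)C(C)(C)C)C[C@@]2(O[C@H](C(C)(C)C)OC2=O)C[C@H]1O[Sm](I)I | intermediate (not isolated)
18 | 5-O-TBS-quinic acid with O1 and C7 tied as the (S)-pivalaldehyde acetal (spiro 2-tert-butyl-1,3-dioxolan-4-one at C1; 3-OH and 4-OH cis to each other and to O1, trans to 5-OTBS) | O[C@H]1[C@H](O[Si](C)(C)C(C)(C)C)C[C@@]2(O[C@H](C(C)(C)C)OC2=O)C[C@H]1O | intermediate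
19 | (−)-quinic acid [(1S,3R,4S,5R)-1,3,4,5-tetrahydroxycyclohexane-1-carboxylic acid] | O[C@H]1[C@H](O)C[C@](O)(C(=O)O)C[C@H]1O | intermediate (not isolated)
20 | 1,5-quinide [(1S,3R,4R,5R)-1,3,4-trihydroxy-6-oxabicyclo[3.2.1]octan-7-one] | O[C@H]1[C@H]2C[C@](O)(C(=O)O2)C[C@H]1O | intermediate
21 | caffeic acid [(E)-3-(3,4-dihydroxyphenyl)prop-2-enoic acid] | OC(=O)/C=C/c1ccc(O)c(O)c1 | starting material
22 | (E)-3-(3,4-diacetoxyphenyl)prop-2-enoic acid | OC(=O)/C=C/c1ccc(OC(C)=O)c(OC(C)=O)c1 | intermediate
23 | (E)-3-(3,4-diacetoxyphenyl)prop-2-enoyl chloride | ClC(=O)/C=C/c1ccc(OC(C)=O)c(OC(C)=O)c1 | intermediate (not isolated)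
24 | 3-O-[(E)-3,4-diacetoxycinnamoyl]-1,5-quinide | O[C@H]1[C@H]2C[C@](O)(C(=O)O2)C[C@H]1OC(=O)/C=C/c1ccc(OC(C)=O)c(OC(C)=O)c1 | intermediate
25 | p-coumaric acid [(E)-3-(4-hydroxyphenyl)prop-2-enoic acid] | OC(=O)/C=C/c1ccc(O)cc1 | starting material
26 | (E)-3-(4-acetoxyphenyl)prop-2-enoic acid | OC(=O)/C=C/c1ccc(OC(C)=O)cc1 | intermediate
27 | (E)-3-(4-acetoxyphenyl)prop-2-enoyl chloride | ClC(=O)/C=C/c1ccc(OC(C)=O)cc1 | intermediate (not isolated)
28 | 3-O-[(E)-3,4-diacetoxycinnamoyl]-4-O-[(E)-4-acetoxycinnamoyl]-1,5-quinide | O=C(/C=C/c1ccc(OC(C)=O)cc1)O[C@H]1[C@H]2C[C@](O)(C(=O)O2)C[C@H]1OC(=O)/C=C/c1ccc(OC(C)=O)c(OC(C)=O)c1 | intermediate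
29 | 3-O-(E)-caffeoyl-4-O-(E)-p-coumaroylquinic acid (CNP0077575.1) | O=C(/C=C/c1ccc(O)cc1)O[C@H]1[C@H](O)C[C@](O)(C(=O)O)C[C@H]1OC(=O)/C=C/c1ccc(O)c(O)c1 | target

Total step count: 14. Longest linear sequence: 12 steps (1–9, 11, 13, 14); steps 10 and 12 are one-step side branches.

Least certain steps

Step 8 (key step). The most likely failure is insufficient diastereoselection, because only one of the two carbons flanking the new bond carries an oxygen, so part of the cis-diol may form on the face of O5; simple reduction of one aldehyde may also compete with coupling. Fallback, from 14 back to 18: ring-closing metathesis of 14 with second-generation Grubbs catalyst (CH2Cl2, 40 °C) would join C3 and C4 as an alkene with loss of 2-methylpropene, giving the spiro cyclohexene F1. Catalytic OsO4 with N-methylmorpholine N-oxide (acetone/H2O) should then add both oxygens from the face anti to the allylic silyloxy group at C5, which gives 18.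

Step 4. The most likely failure is attack of the Grignard reagent on the dioxolanone carbonyl, with ring opening and loss of pivalaldehyde, in competition with addition to the amide. Fallback, from 6 back to 11: 6 would be converted with (COCl)2 and catalytic DMF into the acid chloride F2. 9 would be transmetalated with ZnCl2 to (2-methylprop-1-en-1-yl)zinc chloride F3, and the two coupled in a Negishi acylation with Pd(PPh3)4 (zerovalent palladium) in THF at 0 °C to give 11. Organozinc reagents do not add to esters or lactones.

Step 5. The most likely failure is poor facial selectivity: the β-branched methylene side may not be small enough against the alkenyl side, and the catalyst may be mismatched with C1. Fallback, from 11 back to 13: a Luche reduction (NaBH4, CeCl3·7H2O, THF/MeOH, −78 °C) would give 13 together with its C5 epimer F4. After separation, F4 would be inverted by a Mitsunobu reaction with chloroacetic acid (PPh3, diisopropyl azodicarboxylate) to the chloroacetate F5, which thiourea and NaHCO3 in ethanol would cleave to 13 without touching the dioxolanone.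

Step 6. The most likely failure is intramolecular transacylation: the C5 hydroxyl of 13 may attack the ring carbonyl through a five-membered transition state, favoured by the quaternary C1, with loss of pivalaldehyde before silylation is complete. Fallback, from 13 back to 20: the same process would be driven to completion with catalytic p-TsOH in CH2Cl2 to give the γ-lactone F6, in which the allyl and alkenyl groups are cis. Ring-closing metathesis with second-generation Grubbs catalyst would give the bicyclic alkene F7, and OsO4 with N-methylmorpholine N-oxide should dihydroxylate it anti to the lactone bridge to give 20. This path bypasses steps 7 to 9.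

Step 11. The most likely failure is incomplete regioselection between O3 and O4, or acyl migration between them in pyridine, which would scramble the two acyl groups. Fallback, from 20 back to 28: the bulkier TBSCl (imidazole, DMF) would silylate the equatorial O3 to give F8. 27 with pyridine and DMAP would acylate O4 to give F9, and HF·pyridine in THF would remove the silyl group under acidic, non-migrating conditions to give F10. 23 in pyridine would then acylate O3 to give 28.

Step 14. The most likely failure is acyl migration from O4 to the liberated O5, or partial loss of a cinnamate, during the long acid exposure that aryl acetates need. Fallback, from 28 back to 29: the three aryl acetates would be removed first by chemoselective hydrazinolysis (N2H4·HOAc, DMF, 0 °C) to give the free-phenol lactone F11. The lactone alone would then be opened by brief treatment with 0.5 M aq. HCl in MeCN at room temperature to give 29.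

Further compounds

F1 | step 8 | spiro cyclohexene: (S)-pivalaldehyde acetal of 5-O-TBS-3,4-dideoxy-3,4-didehydroquinic acid (C3=C4) | C1=C[C@H](O[Si](C)(C)C(C)(C)C)C[C@@]2(O[C@H](C(C)(C)C)OC2=O)C1
F2 | step 4 | 2-[(2S,4S)-2-tert-butyl-5-oxo-4-(prop-2-en-1-yl)-1,3-dioxolan-4-yl]acetyl chloride | O=C(Cl)C[C@]1(CC=C)O[C@H](C(C)(C)C)OC1=O
F3 | step 4 | (2-methylprop-1-en-1-yl)zinc chloride | CC(C)=C[Zn]Cl
F4 | step 5 | (2S,5S)-2-tert-butyl-5-[(2S)-2-hydroxy-4-methylpent-3-en-1-yl]-5-(prop-2-en-1-yl)-1,3-dioxolan-4-one (C5 epimer of 13) | CC(C)=C[C@@H](O)C[C@]1(CC=C)O[C@H](C(C)(C)C)OC1=O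
F5 | step 5 | chloroacetate of 13 [(2R)-carbinol ester] | CC(C)=C[C@H](OC(=O)CCl)C[C@]1(CC=C)O[C@H](C(C)(C)C)OC1=O
F6 | step 6 | (3S,5R)-3-hydroxy-5-(2-methylprop-1-en-1-yl)-3-(prop-2-en-1-yl)oxolan-2-one | CC(C)=C[C@H]1C[C@@](O)(CC=C)C(=O)O1
F7 | step 6 | (1S,5R)-1-hydroxy-6-oxabicyclo[3.2.1]oct-3-en-7-one | C1=C[C@H]2C[C@](O)(C(=O)O2)C1
F8 | step 11 | 3-O-(tert-butyldimethylsilyl)-1,5-quinide | O[C@H]1[C@H]2C[C@](O)(C(=O)O2)C[C@H]1O[Si](C)(C)C(C)(C)C
F9 | step 11 | 3-O-(tert-butyldimethylsilyl)-4-O-[(E)-4-acetoxycinnamoyl]-1,5-quinide | CC(=O)Oc1ccc(/C=C/C(=O)O[C@H]2[C@H]3C[C@](O)(C(=O)O3)C[C@H]2O[Si](C)(C)C(C)(C)C)cc1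
F10 | step 11 | 4-O-[(E)-4-acetoxycinnamoyl]-1,5-quinide | CC(=O)Oc1ccc(/C=C/C(=O)O[C@H]2[C@H]3C[C@](O)(C(=O)O3)C[C@H]2O)cc1
F11 | step 14 | 3-O-(E)-caffeoyl-4-O-(E)-p-coumaroyl-1,5-quinide | O=C(/C=C/c1ccc(O)cc1)O[C@H]1[C@H]2C[C@](O)(C(=O)O2)C[C@H]1OC(=O)/C=C/c1ccc(O)c(O)c1
A1 | alternative 1 | (−)-shikimic acid [(3R,4S,5R)-3,4,5-trihydroxycyclohex-1-ene-1-carboxylic acid] | O[C@H]1[C@H](O)CC(C(=O)O)=C[C@H]1O
A2 | alternative 1 | 5-O-TBS-3,4-O-isopropylidene-shikimyl alcohol (C7 primary allylic alcohol) | CC1(C)O[C@H]2[C@H](O[Si](C)(C)C(C)(C)C)CC(CO)=C[C@H]2O1
A3 | alternative 1 | 1,2-anhydro-5-O-TBS-3,4-O-isopropylidene quinyl alcohol (oxirane on the face of O3 and O4) | CC1(C)O[C@H]2[C@H](O[Si](C)(C)C(C)(C)C)C[C@@]3(CO)O[C@H]3[C@H]2O1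
A4 | alternative 2 | phosphoenolpyruvic acid | C=C(OP(=O)(O)O)C(=O)O
A5 | alternative 2 | D-erythrose 4-phosphate [(2R,3R)-2,3-dihydroxy-4-oxobutyl dihydrogen phosphate] | O=C[C@H](O)[C@H](O)COP(=O)(O)O
A6 | alternative 2 | 3-deoxy-D-arabino-hept-2-ulosonic acid 7-phosphate (open-chain form; 4R,5S,6R) | OC(=O)C(=O)C[C@@H](O)[C@H](O)[C@H](O)COP(=O)(O)O
A7 | alternative 2 | 3-dehydroquinic acid | O[C@H]1[C@H](O)C[C@](O)(C(=O)O)CC1=O
A8 | alternative 3 | buta-1,3-diene | C=CC=C
A9 | alternative 3 | 2-(benzoyloxy)acrolein (1-formylethenyl benzoate) | C=C(OC(=O)c1ccccc1)C=O
A10 | alternative 3 | (S)-1-formylcyclohex-3-en-1-yl benzoate | C1=CC[C@](OC(=O)c2ccccc2)(C=O)CC1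
A11 | alternative 3 | (1S,5R)-7-oxo-6-oxabicyclo[3.2.1]oct-3-en-1-yl benzoate | C1=C[C@H]2C[C@](OC(=O)c3ccccc3)(C(=O)O2)C1
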